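**Retrosynthetic overview**
1. Target 10 ⇒ global O-debenzylation of tetra-O-benzyl ether 9.
2. Key disconnection: both C–OMe bonds of ring A (C6 and C8) are cut at once ⇒ 6,8-dibromide 6 + NaOMe, a twofold CuBr-catalysed Ullmann methoxylation on the intact flavonol.
3. C–Br ⇒ C–H: regioselective double bromination of ring A in 5-hydroxy tetrabenzyl ether 3.
4. 3 ⇒ quercetin 1 + benzyl bromide 2. No ring is formed: rings A, B and C are bought intact, and ring A is oxygenated late rather than built from a hexasubstituted benzene by the usual chalcone/Algar–Flynn–Oyamada or Allan–Robinson logic.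

Assumption: the target has no stereocentre or other stereogenic element, so it is one achiral compound and needs no stereocontrol; quercetin, a bulk commercial flavonol, is taken as an admissible starting material.

**Route**

Step 1
Reactants: 1 quercetin; 2 benzyl bromide
Product: 3 3,7,3',4'-tetra-O-benzylquercetin
Conditions: BnBr (4.2 equiv), K2CO3 (4.5 equiv), DMF, N2, rt, 16 h; precipitate with water, recrystallise
Reagents that add atoms: benzyl bromide, BrCc1ccccc1
Why: Williamson ether synthesis in which K2CO3 ionises the four acidic hydroxyls (7, 4', 3, 3') while the 5-OH, hydrogen-bonded to the C4 carbonyl, is the least acidic and least nucleophilic and stays free; no stereocentre is involved.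

Step 2
Reactants: 3 3,7,3',4'-tetra-O-benzylquercetin; 4 N-bromosuccinimide
Product: 6 6,8-dibromo-3,7,3',4'-tetra-O-benzylquercetin, via 6-bromo monobromide 5 (not isolated)
Conditions: NBS (2.1 equiv), DMF, 0 °C → rt, dark, 3 h
Reagents that add atoms: N-bromosuccinimide, O=C1CCC(=O)N1Br
Why: Electrophilic aromatic bromination: C6 and C8 are each activated by three oxygen donors (5-OH, 7-OBn, O1) and far more nucleophilic than ring B, which is deactivated by conjugation to the pyranone carbonyl, so C6 (ortho to the free 5-OH) reacts first to give 5 and C8 follows to give 6.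

Step 3
Reactants: 6 6,8-dibromo-3,7,3',4'-tetra-O-benzylquercetin; 7 sodium methoxide
Product: 9 6,8-dimethoxy-3,7,3',4'-tetra-O-benzylquercetin, via 8-bromo-6-methoxy ether 8 (not isolated)
Conditions: NaOMe (25 wt % in MeOH, 10 equiv), CuBr (30 mol %), DMF, Ar, 110 °C, 8 h; then 1 M HCl
Reagents that add atoms: sodium methoxide, [Na+].[O-]C
Why: Ullmann-type CuBr-catalysed C–O coupling (methanolysis of aryl bromides, the bromovanillin-to-syringaldehyde reaction type) on the sodium 5-phenoxide, which shields the pyranone from methoxide; the C6 bromide next to the copper-binding phenoxide is expected to exchange first (8), then C8, and any base-induced ring opening and reclosure (Wessely–Moser) is degenerate because C6 and C8 end up with the same group.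

Step 4
Reactants: 9 6,8-dimethoxy-3,7,3',4'-tetra-O-benzylquercetin
Product: 10 3,5,7,3',4'-pentahydroxy-6,8-dimethoxyflavone
Conditions: H2 (1 atm), 10% Pd/C, THF–MeOH 1:1, rt, 12 h; filter under Ar
Reagents that add atoms: none
Why: Catalytic hydrogenolysis of the four benzylic C–O bonds over Pd/C frees all four hydroxyls under neutral conditions that leave the aryl methyl ethers and the fully substituted C2=C3 bond of the flavonol untouched; the product is achiral.

**Compound list** (all compounds are achiral; no SMILES needs stereodescriptors)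

1 | quercetin (3,5,7,3',4'-pentahydroxyflavone) | O=c1c(O)c(-c2ccc(O)c(O)c2)oc2cc(O)cc(O)c12 | starting material
2 | benzyl bromide | BrCc1ccccc1 | starting material
3 | 3,7,3',4'-tetra-O-benzylquercetin = 3,7-bis(benzyloxy)-2-[3,4-bis(benzyloxy)phenyl]-5-hydroxy-4H-chromen-4-one | O=c1c(OCc2ccccc2)c(-c2ccc(OCc3ccccc3)c(OCc3ccccc3)c2)oc2cc(OCc3ccccc3)cc(O)c12 | intermediate
4 | N-bromosuccinimide | O=C1CCC(=O)N1Br | starting material
5 | 6-bromo-3,7,3',4'-tetra-O-benzylquercetin (6-bromo monobromide, not isolated) | O=c1c(OCc2ccccc2)c(-c2ccc(OCc3ccccc3)c(OCc3ccccc3)c2)oc2cc(OCc3ccccc3)c(Br)c(O)c12 | intermediate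
6 | 6,8-dibromo-3,7,3',4'-tetra-O-benzylquercetin | O=c1c(OCc2ccccc2)c(-c2ccc(OCc3ccccc3)c(OCc3ccccc3)c2)oc2c(Br)c(OCc3ccccc3)c(Br)c(O)c12 | intermediate
7 | sodium methoxide | [Na+].[O-]C | starting material
8 | 8-bromo-6-methoxy-3,7,3',4'-tetra-O-benzylquercetin (8-bromo-6-methoxy ether, not isolated) | O=c1c(OCc2ccccc2)c(-c2ccc(OCc3ccccc3)c(OCc3ccccc3)c2)oc2c(Br)c(OCc3ccccc3)c(OC)c(O)c12 | intermediate
9 | 6,8-dimethoxy-3,7,3',4'-tetra-O-benzylquercetin = 3,7-bis(benzyloxy)-2-[3,4-bis(benzyloxy)phenyl]-5-hydroxy-6,8-dimethoxy-4H-chromen-4-one | O=c1c(OCc2ccccc2)c(-c2ccc(OCc3ccccc3)c(OCc3ccccc3)c2)oc2c(OC)c(OCc3ccccc3)c(OC)c(O)c12 | intermediate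
10 | 3,5,7,3',4'-pentahydroxy-6,8-dimethoxyflavone | COc1c(O)c(OC)c2oc(-c3ccc(O)c(O)c3)c(O)c(=O)c2c1O | target

**Total step count:** 4
**Longest linear sequence:** 4 steps (1 → 3 → 6 → 9 → 10)

**Three steps most likely to fail, with fallbacks**

Step 3 (highest risk). The twofold copper exchange acts on two di-ortho-substituted, electron-rich C–Br bonds and may stall at monobromide 8 or give hydrodebromination. The fallback sets out from 6 and changes both the protecting-group state and the coupling manifold. The 5-OH is capped under forcing conditions (BnBr, K2CO3, DMF, 80 °C) to give 6,8-dibromo-3,5,7,3',4'-penta-O-benzylquercetin F1. On this neutral substrate both methoxy groups are installed by palladium-catalysed C–O cross-coupling with methanol (Pd2(dba)3, tBuBrettPhos, Cs2CO3, MeOH, toluene, 80 °C), giving 6,8-dimethoxy-3,5,7,3',4'-penta-O-benzylquercetin F2. Hydrogenolysis of its five benzyl ethers (H2, Pd/C, THF–MeOH) comes back to the route at target 10.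

Step 2. Over-bromination on ring B or incomplete reaction at C8 would give inseparable mixtures. The fallback sets out from 1 and reverses the order of halogenation and protection. Free quercetin, whose phloroglucinol-type ring A is by far its most nucleophilic site, is brominated with Br2 (2.05 equiv) in AcOH at rt to give 6,8-dibromoquercetin F3. This is then benzylated selectively at the 3-, 7-, 3'- and 4'-hydroxyls (BnBr, K2CO3, DMF, rt to 50 °C), the chelated 5-OH again staying free, and the sequence comes back to the route at 6.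

Step 1. Statistical mixtures of tri-, tetra- and penta-benzyl ethers may lower the yield of 3. The fallback sets out from 1 and replaces selective protection by over-protection followed by chelation-controlled deprotection. Exhaustive benzylation (BnBr 7 equiv, K2CO3, DMF, 80 °C) gives 3,5,7,3',4'-penta-O-benzylquercetin F4. MgBr2·OEt2 in toluene–Et2O at 80 °C then removes only the benzyl group peri to the carbonyl (magnesium chelated between the C4 carbonyl and O5, bromide attacking the benzylic carbon), and the sequence comes back to the route at 3.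

**Further compounds**

F1 | step 3 | 6,8-dibromo-3,5,7,3',4'-penta-O-benzylquercetin | O=c1c(OCc2ccccc2)c(-c2ccc(OCc3ccccc3)c(OCc3ccccc3)c2)oc2c(Br)c(OCc3ccccc3)c(Br)c(OCc3ccccc3)c12
F2 | step 3 | 6,8-dimethoxy-3,5,7,3',4'-penta-O-benzylquercetin | O=c1c(OCc2ccccc2)c(-c2ccc(OCc3ccccc3)c(OCc3ccccc3)c2)oc2c(OC)c(OCc3ccccc3)c(OC)c(OCc3ccccc3)c12
F3 | step 2 | 6,8-dibromoquercetin | O=c1c(O)c(-c2ccc(O)c(O)c2)oc2c(Br)c(O)c(Br)c(O)c12
F4 | step 1 | 3,5,7,3',4'-penta-O-benzylquercetin | O=c1c(OCc2ccccc2)c(-c2ccc(OCc3ccccc3)c(OCc3ccccc3)c2)oc2cc(OCc3ccccc3)cc(OCc3ccccc3)c12
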